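## Retrosynthetic overview

- The strategy rests on inner C2, the single sp3 carbon of the ring C dihydrofuran that carries ring B and bridges phenolic O1 and C3. It is cut at O1–C2 and C2–C3, giving a ring C ortho-quinone methide (methide carbon = C3) and a benzylic sulfonium ylide carbon on ring B.
- The outer dihydrofuran (rings A and B) is cut the same way: a ring B ortho-quinone methide bearing a C5 ester plus a ring A benzylic thiolanium ylide. The C5 ester is then turned into the CH2–S+ handle.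
- Ring order: outer dihydrofuran first (step 12), inner dihydrofuran second (step 23), global desilylation last. Absolute configuration in both annulations comes from (2R,5R)-2,5-dimethylthiolane.
- Fragments: vanillin (ring A), methyl vanillate (ring B), eugenol (ring C), (2S,5S)-hexane-2,5-diol (sulfide).

Key step: step 23

Remark 1: the (2R,5R)-thiolanium ylide is assumed to deliver the (2R,3S) ring; if the sense of induction is the opposite, (2S,5S)-2,5-dimethylthiolane from (2R,5R)-hexane-2,5-diol is used in steps 6 and 15 with nothing else changed.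

Remark 2: alkyl hydroxyls are carried as TBDPS ethers (stable to the sulfinic acid of steps 11 and 22) and the ring A phenol as a TIPS ether (stable to Cs2CO3); all four silyl groups fall to fluoride in one step.

## Route

Step 1
Reactants: 1 (2S,5S)-hexane-2,5-diol
Product: 2 (2S,5S)-hexane-2,5-diyl dimethanesulfonate
Conditions: MsCl, Et3N, CH2Cl2, 0 °C
Reagents that add atoms: methanesulfonyl chloride, CS(=O)(=O)Cl
Why: O-sulfonylation of both secondary alcohols leaves the carbinol carbons untouched, so both centres stay S.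

Step 2
Reactants: 2 (2S,5S)-hexane-2,5-diyl dimethanesulfonate
Product: 3 (2R,5R)-2,5-dimethylthiolane
Conditions: Na2S·9H2O, DMSO, rt; distillation
Reagents that add atoms: sodium sulfide, [Na+].[Na+].[S-2]
Why: double SN2 displacement by sulfide (inter- then intramolecular) inverts both centres, so the S,S dimesylate should give the C2-symmetric R,R thiolane.

Step 3
Reactants: 4 vanillin
Product: 5 3-methoxy-4-(triisopropylsilyloxy)benzaldehyde
Conditions: TIPSCl, imidazole, DMF, rt
Reagents that add atoms: triisopropylsilyl chloride, CC(C)[Si](Cl)(C(C)C)C(C)C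
Why: imidazole-promoted silylation of the phenol gives an aryl silyl ether that tolerates hydride, bromide and carbonate base in the later steps.

Step 4
Reactants: 5 3-methoxy-4-(triisopropylsilyloxy)benzaldehyde
Product: 6 [3-methoxy-4-(triisopropylsilyloxy)phenyl]methanol
Conditions: NaBH4, MeOH, 0 °C
Reagents that add atoms: none
Why: borohydride reduction of an aryl aldehyde is fast at 0 °C and leaves the aryl TIPS ether intact.

Step 5
Reactants: 6 [3-methoxy-4-(triisopropylsilyloxy)phenyl]methanol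
Product: 7 4-(bromomethyl)-2-methoxyphenyl triisopropylsilyl ether
Conditions: CBr4, PPh3, CH2Cl2, 0 °C; used without storage
Reagents that add atoms: carbon tetrabromide, BrC(Br)(Br)Br
Why: the Appel reaction converts the primary benzylic alcohol into the bromide under neutral conditions that spare the silyl ether.

Step 6
Reactants: 7 4-(bromomethyl)-2-methoxyphenyl triisopropylsilyl ether; 3 (2R,5R)-2,5-dimethylthiolane
Product: 8 (2R,5R)-1-[3-methoxy-4-(triisopropylsilyloxy)benzyl]-2,5-dimethylthiolanium tetrafluoroborate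
Conditions: AgBF4, CH2Cl2, 0 °C → rt, dark
Reagents that add atoms: silver tetrafluoroborate, [Ag+].F[B-](F)(F)F
Why: S-alkylation of the hindered sulfide is driven by precipitation of AgBr, and because the sulfide is C2-symmetric the sulfur is not stereogenic, so a single sulfonium salt should form.

Step 7
Reactants: 9 methyl vanillate
Product: 10 methyl 3-formyl-4-hydroxy-5-methoxybenzoate
Conditions: MgCl2, Et3N, (CH2O)n, MeCN, reflux; aq. HCl work-up
Reagents that add atoms: paraformaldehyde (formaldehyde), C=O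
Why: magnesium-phenoxide-directed ortho-formylation (Casnati–Skattebøl) delivers formaldehyde to the only free ortho position, and a second formaldehyde oxidises the benzylic alkoxide to the aldehyde.

Step 8
Reactants: 10 methyl 3-formyl-4-hydroxy-5-methoxybenzoate
Product: 11 methyl 4-hydroxy-3-methoxy-5-vinylbenzoate
Conditions: Ph3PCH3Br, NaN(SiMe3)2 (2.2 equiv of ylide), THF, 0 °C → rt
Reagents that add atoms: methyltriphenylphosphonium bromide, C[P+](c1ccccc1)(c1ccccc1)c1ccccc1.[Br-]
Why: Wittig methylenation of the salicylaldehyde (one equivalent of ylide serves as base for the phenol) is much faster than attack on the aryl ester.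

Step 9
Reactants: 11 methyl 4-hydroxy-3-methoxy-5-vinylbenzoate
Product: 12 methyl 3-(1,2-dihydroxyethyl)-4-hydroxy-5-methoxybenzoate (racemic)
Conditions: OsO4 (2 mol %), NMO, acetone/H2O, rt
Reagents that add atoms: N-methylmorpholine N-oxide, C[N+]1([O-])CCOCC1; water, O
Why: Upjohn dihydroxylation of the styrene gives the 1,2-diol; the new benzylic centre is racemic and is erased later at the quinone methide stage.

Step 10
Reactants: 12 methyl 3-(1,2-dihydroxyethyl)-4-hydroxy-5-methoxybenzoate (racemic)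
Product: 13 methyl 3-[2-(tert-butyldiphenylsilyloxy)-1-hydroxyethyl]-4-hydroxy-5-methoxybenzoate (racemic)
Conditions: TBDPSCl (1.05 equiv), imidazole, CH2Cl2, 0 °C
Reagents that add atoms: tert-butyldiphenylsilyl chloride, CC(C)(C)[Si](Cl)(c1ccccc1)c1ccccc1
Why: the bulky silyl chloride should select the primary alcohol over the secondary benzylic alcohol and the 2,6-disubstituted, hydrogen-bonded phenol.

Step 11
Reactants: 13 methyl 3-[2-(tert-butyldiphenylsilyloxy)-1-hydroxyethyl]-4-hydroxy-5-methoxybenzoate (racemic)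
Product: 14 methyl 3-[2-(tert-butyldiphenylsilyloxy)-1-tosylethyl]-4-hydroxy-5-methoxybenzoate (racemic; ring B sulfone)
Conditions: p-TolSO2H (3 equiv), CH2Cl2, rt → 40 °C
Reagents that add atoms: p-toluenesulfinic acid, Cc1ccc(S(=O)O)cc1
Why: acid-promoted dehydration of the ortho-hydroxybenzyl alcohol and S-capture by sulfinate is the standard entry to 2-(1-tosylalkyl)phenols, and the TBDPS ether withstands the sulfinic acid.

Step 12
Reactants: 14 methyl 3-[2-(tert-butyldiphenylsilyloxy)-1-tosylethyl]-4-hydroxy-5-methoxybenzoate (racemic; ring B sulfone); 8 (2R,5R)-1-[3-methoxy-4-(triisopropylsilyloxy)benzyl]-2,5-dimethylthiolanium tetrafluoroborate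
Product: 18 methyl (2R,3S)-3-[(tert-butyldiphenylsilyloxy)methyl]-7-methoxy-2-[3-methoxy-4-(triisopropylsilyloxy)phenyl]-2,3-dihydrobenzofuran-5-carboxylate, via ring B ortho-quinone methide 15 (not isolated), via ring A benzylic ylide 16 (not isolated), via ring B anti betaine 17 (not isolated)
Conditions: powdered Cs2CO3 (3 equiv), CH2Cl2, 0 °C → rt; 14 added slowly to 8 (1.3 equiv)
Reagents that add atoms: none
Why: base-mediated formal [4+1] annulation in which the phenoxide of 14 expels sulfinate to give 15, ylide 16 adds to the methide carbon, and the phenoxide of 17 displaces the thiolane by 5-exo-tet SN2 closure; C2 is set by the C2-symmetric thiolane and C3 by the faster, trans-selective closure of the anti betaine.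

Step 13
Reactants: 18 methyl (2R,3S)-3-[(tert-butyldiphenylsilyloxy)methyl]-7-methoxy-2-[3-methoxy-4-(triisopropylsilyloxy)phenyl]-2,3-dihydrobenzofuran-5-carboxylate
Product: 19 {(2R,3S)-3-[(tert-butyldiphenylsilyloxy)methyl]-7-methoxy-2-[3-methoxy-4-(triisopropylsilyloxy)phenyl]-2,3-dihydrobenzofuran-5-yl}methanol
Conditions: i-Bu2AlH (2.5 equiv), CH2Cl2, −78 °C; aq. potassium sodium tartrate
Reagents that add atoms: none
Why: hydride reduction of the aryl ester to the benzylic alcohol touches neither the silyl ethers nor the two stereocentres.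

Step 14
Reactants: 19 {(2R,3S)-3-[(tert-butyldiphenylsilyloxy)methyl]-7-methoxy-2-[3-methoxy-4-(triisopropylsilyloxy)phenyl]-2,3-dihydrobenzofuran-5-yl}methanol
Product: 20 (2R,3S)-5-(bromomethyl)-3-[(tert-butyldiphenylsilyloxy)methyl]-7-methoxy-2-[3-methoxy-4-(triisopropylsilyloxy)phenyl]-2,3-dihydrobenzofuran
Conditions: CBr4, PPh3, 2,6-lutidine, CH2Cl2, 0 °C; used without storage
Reagents that add atoms: carbon tetrabromide, BrC(Br)(Br)Br
Why: the buffered Appel reaction converts the primary benzylic alcohol into the bromide without acid that could ionise the benzylic C2–O bond.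

Step 15
Reactants: 20 (2R,3S)-5-(bromomethyl)-3-[(tert-butyldiphenylsilyloxy)methyl]-7-methoxy-2-[3-methoxy-4-(triisopropylsilyloxy)phenyl]-2,3-dihydrobenzofuran; 3 (2R,5R)-2,5-dimethylthiolane
Product: 21 (2R,5R)-1-({(2R,3S)-3-[(tert-butyldiphenylsilyloxy)methyl]-7-methoxy-2-[3-methoxy-4-(triisopropylsilyloxy)phenyl]-2,3-dihydrobenzofuran-5-yl}methyl)-2,5-dimethylthiolanium tetrafluoroborate (outer-unit sulfonium salt)
Conditions: AgBF4, CH2Cl2, 0 °C → rt, dark
Reagents that add atoms: silver tetrafluoroborate, [Ag+].F[B-](F)(F)F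
Why: silver-assisted S-alkylation as in step 6; the para-alkoxybenzyl bromide is a reactive electrophile and the non-nucleophilic counter-ion keeps the salt from reverting.

Step 16
Reactants: 22 eugenol
Product: 24 dihydroconiferyl alcohol [4-(3-hydroxypropyl)-2-methoxyphenol], via bis(9-BBN) adduct 23 (not isolated)
Conditions: 9-BBN (2.2 equiv), THF, rt; then NaOH, H2O2, 0 °C → rt
Reagents that add atoms: hydrogen peroxide, OO
Why: anti-Markovnikov hydroboration of the terminal alkene (the second equivalent of borane is taken up by the phenol) followed by oxidation of the C–B bond gives the primary alcohol.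

Step 17
Reactants: 24 dihydroconiferyl alcohol [4-(3-hydroxypropyl)-2-methoxyphenol]
Product: 25 4-[3-(tert-butyldiphenylsilyloxy)propyl]-2-methoxyphenol
Conditions: TBDPSCl (1.05 equiv), imidazole, CH2Cl2, 0 °C
Reagents that add atoms: tert-butyldiphenylsilyl chloride, CC(C)(C)[Si](Cl)(c1ccccc1)c1ccccc1
Why: under neutral imidazole conditions the primary alcohol should be silylated in preference to the hydrogen-bonded guaiacol phenol.

Step 18
Reactants: 25 4-[3-(tert-butyldiphenylsilyloxy)propyl]-2-methoxyphenol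
Product: 26 5-[3-(tert-butyldiphenylsilyloxy)propyl]-2-hydroxy-3-methoxybenzaldehyde
Conditions: MgCl2, Et3N, (CH2O)n, MeCN, reflux; aq. HCl work-up
Reagents that add atoms: paraformaldehyde (formaldehyde), C=O
Why: magnesium-mediated ortho-formylation as in step 7 has only one free ortho position, and its non-acidic conditions keep the silyl ether.

Step 19
Reactants: 26 5-[3-(tert-butyldiphenylsilyloxy)propyl]-2-hydroxy-3-methoxybenzaldehyde
Product: 27 4-[3-(tert-butyldiphenylsilyloxy)propyl]-2-methoxy-6-vinylphenol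
Conditions: Ph3PCH3Br, NaN(SiMe3)2 (2.2 equiv of ylide), THF, 0 °C → rt
Reagents that add atoms: methyltriphenylphosphonium bromide, C[P+](c1ccccc1)(c1ccccc1)c1ccccc1.[Br-]
Why: Wittig methylenation of the salicylaldehyde, with one equivalent of ylide consumed as base for the phenol.

Step 20
Reactants: 27 4-[3-(tert-butyldiphenylsilyloxy)propyl]-2-methoxy-6-vinylphenol
Product: 28 1-{5-[3-(tert-butyldiphenylsilyloxy)propyl]-2-hydroxy-3-methoxyphenyl}ethane-1,2-diol (racemic)
Conditions: OsO4 (2 mol %), NMO, acetone/H2O, rt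
Reagents that add atoms: N-methylmorpholine N-oxide, C[N+]1([O-])CCOCC1; water, O
Why: Upjohn dihydroxylation of the styrene; the racemic benzylic centre is erased later at the quinone methide stage.

Step 21
Reactants: 28 1-{5-[3-(tert-butyldiphenylsilyloxy)propyl]-2-hydroxy-3-methoxyphenyl}ethane-1,2-diol (racemic)
Product: 29 2-[2-(tert-butyldiphenylsilyloxy)-1-hydroxyethyl]-4-[3-(tert-butyldiphenylsilyloxy)propyl]-6-methoxyphenol (racemic)
Conditions: TBDPSCl (1.05 equiv), imidazole, CH2Cl2, 0 °C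
Reagents that add atoms: tert-butyldiphenylsilyl chloride, CC(C)(C)[Si](Cl)(c1ccccc1)c1ccccc1
Why: selective silylation of the primary alcohol over the secondary benzylic alcohol and the hindered phenol, as in step 10.

Step 22
Reactants: 29 2-[2-(tert-butyldiphenylsilyloxy)-1-hydroxyethyl]-4-[3-(tert-butyldiphenylsilyloxy)propyl]-6-methoxyphenol (racemic)
Product: 30 2-[2-(tert-butyldiphenylsilyloxy)-1-tosylethyl]-4-[3-(tert-butyldiphenylsilyloxy)propyl]-6-methoxyphenol (racemic; ring C sulfone)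
Conditions: p-TolSO2H (3 equiv), CH2Cl2, rt
Reagents that add atoms: p-toluenesulfinic acid, Cc1ccc(S(=O)O)cc1
Why: acid-promoted substitution of the ortho-hydroxybenzyl alcohol by sulfinate at sulfur, as in step 11 but on a more electron-rich ring that should ionise more readily.

Step 23
Reactants: 30 2-[2-(tert-butyldiphenylsilyloxy)-1-tosylethyl]-4-[3-(tert-butyldiphenylsilyloxy)propyl]-6-methoxyphenol (racemic; ring C sulfone); 21 (2R,5R)-1-({(2R,3S)-3-[(tert-butyldiphenylsilyloxy)methyl]-7-methoxy-2-[3-methoxy-4-(triisopropylsilyloxy)phenyl]-2,3-dihydrobenzofuran-5-yl}methyl)-2,5-dimethylthiolanium tetrafluoroborate (outer-unit sulfonium salt)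
Product: 34 tetrasilyl ether of the target with (2R,3S) configuration at both dihydrofuran rings (three TBDPS ethers on the alkyl oxygens and one TIPS ether on the ring A phenol), via ring C ortho-quinone methide 31 (not isolated), via outer-unit benzylic ylide 32 (not isolated), via ring C anti betaine 33 (not isolated)
Conditions: powdered Cs2CO3 (3 equiv), CH2Cl2, 0 °C → rt; 30 (1.2 equiv) added over several hours to 21
Reagents that add atoms: none
Why: Cs2CO3 turns phenol 30 into its phenoxide, which expels p-toluenesulfinate to give ortho-quinone methide 31 (methide carbon = future C3), and it also deprotonates 21 to the semi-stabilised benzylic ylide 32; the ylide carbon adds to the methide carbon (C2–C3), rearomatising ring C to phenoxide betaine 33, and the phenoxide then displaces the thiolane at C2 with inversion (O1–C2). The closest known reaction type is the base-mediated formal [4+1] annulation of ortho-quinone methides from 2-(1-tosylalkyl)phenols with sulfonium ylides, combined with benzylidene transfer from C2-symmetric thiolanium ylides as practised in asymmetric epoxidation. The inner dihydrofuran ring closes by 5-exo-tet SN2 displacement of the sulfide. C2 is controlled by the (2R,5R)-dimethylthiolane, whose two methyl groups leave one ylide conformer with one open face, and C3 follows because addition is reversible and the anti betaine closes faster, so the ring should come out trans; the remote outer stereocentres should exert little bias, so reagent control decides. The step needs ylide capture to outrun tautomerisation of the alkyl-substituted methide to the vinylphenol and its oligomerisation, which slow release of 31 into a solution already holding the ylide secures, and it needs attack at the methide carbon only, which the aromatisation gained in the 1,4-addition secures.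

Step 24
Reactants: 34 tetrasilyl ether of the target
Product: 35 CNP0599161.1 (target)
Conditions: Bu4NF (excess), AcOH, THF, rt
Reagents that add atoms: none
Why: buffered fluoride cleaves the three TBDPS ethers and the aryl TIPS ether in one operation, and buffering should keep the liberated para-hydroxyphenyl group from opening the benzylic ether as its phenoxide, so the four stereocentres remain.

## Compound list

1 | (2S,5S)-hexane-2,5-diol | C[C@H](O)CC[C@H](C)O | starting material
2 | (2S,5S)-hexane-2,5-diyl dimethanesulfonate | C[C@H](OS(C)(=O)=O)CC[C@H](C)OS(C)(=O)=O | intermediate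
3 | (2R,5R)-2,5-dimethylthiolane | C[C@@H]1CC[C@@H](C)S1 | intermediate
4 | vanillin | COc1cc(C=O)ccc1O | starting material
5 | 3-methoxy-4-(triisopropylsilyloxy)benzaldehyde | COc1cc(C=O)ccc1O[Si](C(C)C)(C(C)C)C(C)C | intermediate
6 | [3-methoxy-4-(triisopropylsilyloxy)phenyl]methanol | COc1cc(CO)ccc1O[Si](C(C)C)(C(C)C)C(C)C | intermediate
7 | 4-(bromomethyl)-2-methoxyphenyl triisopropylsilyl ether | COc1cc(CBr)ccc1O[Si](C(C)C)(C(C)C)C(C)C | intermediate
8 | (2R,5R)-1-[3-methoxy-4-(triisopropylsilyloxy)benzyl]-2,5-dimethylthiolanium tetrafluoroborate | COc1cc(C[S+]2[C@H](C)CC[C@H]2C)ccc1O[Si](C(C)C)(C(C)C)C(C)C.F[B-](F)(F)F | intermediate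
9 | methyl vanillate | COc1cc(C(=O)OC)ccc1O | starting material
10 | methyl 3-formyl-4-hydroxy-5-methoxybenzoate | COc1cc(C(=O)OC)cc(C=O)c1O | intermediate
11 | methyl 4-hydroxy-3-methoxy-5-vinylbenzoate | COc1cc(C(=O)OC)cc(C=C)c1O | intermediate
12 | methyl 3-(1,2-dihydroxyethyl)-4-hydroxy-5-methoxybenzoate (racemic) | COc1cc(C(=O)OC)cc(C(O)CO)c1O | intermediate
13 | methyl 3-[2-(tert-butyldiphenylsilyloxy)-1-hydroxyethyl]-4-hydroxy-5-methoxybenzoate (racemic) | COc1cc(C(=O)OC)cc(C(O)CO[Si](c2ccccc2)(c2ccccc2)C(C)(C)C)c1O | intermediate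
14 | methyl 3-[2-(tert-butyldiphenylsilyloxy)-1-tosylethyl]-4-hydroxy-5-methoxybenzoate (racemic; ring B sulfone) | COc1cc(C(=O)OC)cc(C(CO[Si](c2ccccc2)(c2ccccc2)C(C)(C)C)S(=O)(=O)c2ccc(C)cc2)c1O | intermediate
15 | ring B ortho-quinone methide (not isolated) | COC1=CC(C(=O)OC)=CC(=CCO[Si](c2ccccc2)(c2ccccc2)C(C)(C)C)C1=O | intermediate
16 | ring A benzylic ylide (not isolated) | COc1cc([CH-][S+]2[C@H](C)CC[C@H]2C)ccc1O[Si](C(C)C)(C(C)C)C(C)C | intermediate
17 | ring B anti betaine (not isolated) | COc1cc([C@@H]([S+]2[C@H](C)CC[C@H]2C)[C@H](CO[Si](c4ccccc4)(c5ccccc5)C(C)(C)C)c3cc(C(=O)OC)cc(OC)c3[O-])ccc1O[Si](C(C)C)(C(C)C)C(C)C | intermediate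
18 | methyl (2R,3S)-3-[(tert-butyldiphenylsilyloxy)methyl]-7-methoxy-2-[3-methoxy-4-(triisopropylsilyloxy)phenyl]-2,3-dihydrobenzofuran-5-carboxylate | COc1cc([C@@H]2Oc3c(OC)cc(C(=O)OC)cc3[C@H]2CO[Si](c4ccccc4)(c5ccccc5)C(C)(C)C)ccc1O[Si](C(C)C)(C(C)C)C(C)C | intermediate
19 | {(2R,3S)-3-[(tert-butyldiphenylsilyloxy)methyl]-7-methoxy-2-[3-methoxy-4-(triisopropylsilyloxy)phenyl]-2,3-dihydrobenzofuran-5-yl}methanol | COc1cc([C@@H]2Oc3c(OC)cc(CO)cc3[C@H]2CO[Si](c4ccccc4)(c5ccccc5)C(C)(C)C)ccc1O[Si](C(C)C)(C(C)C)C(C)C | intermediate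
20 | (2R,3S)-5-(bromomethyl)-3-[(tert-butyldiphenylsilyloxy)methyl]-7-methoxy-2-[3-methoxy-4-(triisopropylsilyloxy)phenyl]-2,3-dihydrobenzofuran | COc1cc([C@@H]2Oc3c(OC)cc(CBr)cc3[C@H]2CO[Si](c4ccccc4)(c5ccccc5)C(C)(C)C)ccc1O[Si](C(C)C)(C(C)C)C(C)C | intermediate
21 | outer-unit (2R,5R)-2,5-dimethylthiolanium tetrafluoroborate | COc1cc([C@@H]2Oc3c(OC)cc(C[S+]6[C@H](C)CC[C@H]6C)cc3[C@H]2CO[Si](c4ccccc4)(c5ccccc5)C(C)(C)C)ccc1O[Si](C(C)C)(C(C)C)C(C)C.F[B-](F)(F)F | intermediate
22 | eugenol | COc1cc(CC=C)ccc1O | starting material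
23 | bis(9-BBN) adduct of eugenol, B–C at the chain terminus and B–O at the phenol (not isolated) | COc1cc(CCCB2C3CCCC2CCC3)ccc1OB1C2CCCC1CCC2 | intermediate
24 | dihydroconiferyl alcohol | COc1cc(CCCO)ccc1O | intermediate
25 | 4-[3-(tert-butyldiphenylsilyloxy)propyl]-2-methoxyphenol | COc1cc(CCCO[Si](c2ccccc2)(c2ccccc2)C(C)(C)C)ccc1O | intermediate
26 | 5-[3-(tert-butyldiphenylsilyloxy)propyl]-2-hydroxy-3-methoxybenzaldehyde | COc1cc(CCCO[Si](c2ccccc2)(c2ccccc2)C(C)(C)C)cc(C=O)c1O | intermediate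
27 | 4-[3-(tert-butyldiphenylsilyloxy)propyl]-2-methoxy-6-vinylphenol | COc1cc(CCCO[Si](c2ccccc2)(c2ccccc2)C(C)(C)C)cc(C=C)c1O | intermediate
28 | 1-{5-[3-(tert-butyldiphenylsilyloxy)propyl]-2-hydroxy-3-methoxyphenyl}ethane-1,2-diol (racemic) | COc1cc(CCCO[Si](c2ccccc2)(c2ccccc2)C(C)(C)C)cc(C(O)CO)c1O | intermediate
29 | 2-[2-(tert-butyldiphenylsilyloxy)-1-hydroxyethyl]-4-[3-(tert-butyldiphenylsilyloxy)propyl]-6-methoxyphenol (racemic) | COc1cc(CCCO[Si](c2ccccc2)(c2ccccc2)C(C)(C)C)cc(C(O)CO[Si](c2ccccc2)(c2ccccc2)C(C)(C)C)c1O | intermediate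
30 | 2-[2-(tert-butyldiphenylsilyloxy)-1-tosylethyl]-4-[3-(tert-butyldiphenylsilyloxy)propyl]-6-methoxyphenol (racemic; ring C sulfone) | COc1cc(CCCO[Si](c2ccccc2)(c2ccccc2)C(C)(C)C)cc(C(CO[Si](c2ccccc2)(c2ccccc2)C(C)(C)C)S(=O)(=O)c2ccc(C)cc2)c1O | intermediate
31 | ring C ortho-quinone methide (not isolated) | COC1=CC(CCCO[Si](c2ccccc2)(c2ccccc2)C(C)(C)C)=CC(=CCO[Si](c2ccccc2)(c2ccccc2)C(C)(C)C)C1=O | intermediate
32 | outer-unit benzylic ylide (not isolated) | COc1cc([C@@H]2Oc3c(OC)cc([CH-][S+]6[C@H](C)CC[C@H]6C)cc3[C@H]2CO[Si](c4ccccc4)(c5ccccc5)C(C)(C)C)ccc1O[Si](C(C)C)(C(C)C)C(C)C | intermediate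
33 | ring C anti betaine (not isolated) | COc1cc([C@@H]2Oc3c(OC)cc([C@@H]([S+]4[C@H](C)CC[C@H]4C)[C@H](CO[Si](c6ccccc6)(c7ccccc7)C(C)(C)C)c5cc(CCCO[Si](c6ccccc6)(c7ccccc7)C(C)(C)C)cc(OC)c5[O-])cc3[C@H]2CO[Si](c6ccccc6)(c7ccccc7)C(C)(C)C)ccc1O[Si](C(C)C)(C(C)C)C(C)C | intermediate
34 | tetrasilyl ether of the target, (2R,3S) at both dihydrofuran rings | COc1cc([C@@H]2Oc3c(OC)cc([C@@H]4Oc5c(OC)cc(CCCO[Si](c6ccccc6)(c7ccccc7)C(C)(C)C)cc5[C@H]4CO[Si](c6ccccc6)(c7ccccc7)C(C)(C)C)cc3[C@H]2CO[Si](c6ccccc6)(c7ccccc7)C(C)(C)C)ccc1O[Si](C(C)C)(C(C)C)C(C)C | intermediate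
35 | CNP0599161.1 | COc1cc([C@@H]2Oc3c(OC)cc([C@@H]4Oc5c(OC)cc(CCCO)cc5[C@H]4CO)cc3[C@H]2CO)ccc1O | target

## Step count and risk

Total step count: 24.

Longest linear sequence: 11 steps (methyl vanillate 9 through steps 7–15, then steps 23 and 24).

Steps most likely to fail:

**1. Step 23 (key annulation).** The methide 31, which carries a CH2OSi group, may isomerise by 1,5-hydrogen shift to the 2-(2-silyloxyvinyl)phenol. The liberated sulfinate may also debenzylate the hindered sulfonium salt before the ylide forms and is captured, and facial selectivity at the ylide carbon may be incomplete. The fallback forms O1–C2 first and C2–C3 second, by Williamson etherification and carbenoid C–H insertion. It sets out from vinylphenol 27 and bromide 20 and rejoins the route at target 35.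
- K2CO3 in DMF joins 27 and 20 to the aryl benzyl ether styrene F1.
- 9-BBN followed by NaBO3·4H2O gives the 2-arylethanol F2.
- TEMPO/PhI(OAc)2 in MeCN/H2O gives the arylacetic acid F3, and Me3SiCHN2 its methyl ester F4.
- Diazo transfer with p-acetamidobenzenesulfonyl azide and DBU gives the aryldiazoacetate F5.
- Dirhodium tetrakis[N-phthaloyl-(S)-tert-leucinate], Rh2(S-PTTL)4 (or its antipode, whichever sets 2R), in toluene at −60 °C should insert the carbenoid into the benzylic O–CH2 bond to give the cis-dihydrobenzofuran ester F6.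
- DBU in toluene epimerises C3 to the trans ester F7.
- i-Bu2AlH reduces the ester to the alcohol F8, which Bu4NF/AcOH converts into 35.

**2. Step 12 (outer annulation).** The same competition between ylide capture and methide tautomerisation applies, and enantioselectivity from the thiolane may be insufficient on this first use. The fallback is the same etherification and C–H insertion logic; it sets out from vinylphenol 11 and bromide 7 and rejoins at 18.
- K2CO3 in DMF gives the aryl benzyl ether styrene F9.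
- 9-BBN followed by NaBO3·4H2O gives the alcohol F10.
- TEMPO/PhI(OAc)2 gives the acid F11, and Me3SiCHN2 the diester F12.
- Diazo transfer gives the aryldiazoacetate F13.
- Rh2(S-PTTL)4 (or its antipode) gives the cis diester F14, and DBU in toluene the trans diester F15.
- LiBH4 in THF at 0 °C should reduce the aliphatic ester in preference to the deactivated aryl ester, giving the hydroxy ester F16.
- TBDPSCl/imidazole converts F16 into 18.

**3. Step 11 (sulfination on the ester-bearing ring).** Ionisation of the benzylic alcohol is slowed by the β-silyloxy group and the meta ester. This may allow hydride shift to the arylacetaldehyde (and hence a benzofuran) or loss of the silyl ether before sulfinate capture. The fallback replaces ionisation by SN2 thioetherification and oxidation; it sets out from 13 and rejoins at 14.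
- PBu3 and di-p-tolyl disulfide in THF (Hata reaction) should give the benzylic p-tolyl sulfide F17.
- mCPBA (2.2 equiv, NaHCO3, CH2Cl2, 0 °C) oxidises F17 to sulfone 14.

Further compounds
F1 | step 23 | aryl benzyl ether of 27 with the outer unit (styrene) | COc1cc([C@@H]2Oc3c(OC)cc(COc6c(OC)cc(CCCO[Si](c7ccccc7)(c8ccccc8)C(C)(C)C)cc6C=C)cc3[C@H]2CO[Si](c4ccccc4)(c5ccccc5)C(C)(C)C)ccc1O[Si](C(C)C)(C(C)C)C(C)C
F2 | step 23 | 2-arylethanol from hydroboration of F1 | COc1cc([C@@H]2Oc3c(OC)cc(COc6c(OC)cc(CCCO[Si](c7ccccc7)(c8ccccc8)C(C)(C)C)cc6CCO)cc3[C@H]2CO[Si](c4ccccc4)(c5ccccc5)C(C)(C)C)ccc1O[Si](C(C)C)(C(C)C)C(C)C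
F3 | step 23 | arylacetic acid | COc1cc([C@@H]2Oc3c(OC)cc(COc6c(OC)cc(CCCO[Si](c7ccccc7)(c8ccccc8)C(C)(C)C)cc6CC(=O)O)cc3[C@H]2CO[Si](c4ccccc4)(c5ccccc5)C(C)(C)C)ccc1O[Si](C(C)C)(C(C)C)C(C)C
F4 | step 23 | methyl arylacetate | COc1cc([C@@H]2Oc3c(OC)cc(COc6c(OC)cc(CCCO[Si](c7ccccc7)(c8ccccc8)C(C)(C)C)cc6CC(=O)OC)cc3[C@H]2CO[Si](c4ccccc4)(c5ccccc5)C(C)(C)C)ccc1O[Si](C(C)C)(C(C)C)C(C)C
F5 | step 23 | methyl aryldiazoacetate | COc1cc([C@@H]2Oc3c(OC)cc(COc6c(OC)cc(CCCO[Si](c7ccccc7)(c8ccccc8)C(C)(C)C)cc6C(=[N+]=[N-])C(=O)OC)cc3[C@H]2CO[Si](c4ccccc4)(c5ccccc5)C(C)(C)C)ccc1O[Si](C(C)C)(C(C)C)C(C)C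
F6 | step 23 | cis inner ester, (2R,3S) at the inner ring | COc1cc([C@@H]2Oc3c(OC)cc([C@@H]4Oc5c(OC)cc(CCCO[Si](c6ccccc6)(c7ccccc7)C(C)(C)C)cc5[C@@H]4C(=O)OC)cc3[C@H]2CO[Si](c6ccccc6)(c7ccccc7)C(C)(C)C)ccc1O[Si](C(C)C)(C(C)C)C(C)C
F7 | step 23 | trans inner ester, (2R,3R) at the inner ring | COc1cc([C@@H]2Oc3c(OC)cc([C@@H]4Oc5c(OC)cc(CCCO[Si](c6ccccc6)(c7ccccc7)C(C)(C)C)cc5[C@H]4C(=O)OC)cc3[C@H]2CO[Si](c6ccccc6)(c7ccccc7)C(C)(C)C)ccc1O[Si](C(C)C)(C(C)C)C(C)C
F8 | step 23 | trisilyl ether of the target with free inner 3-hydroxymethyl | COc1cc([C@@H]2Oc3c(OC)cc([C@@H]4Oc5c(OC)cc(CCCO[Si](c6ccccc6)(c7ccccc7)C(C)(C)C)cc5[C@H]4CO)cc3[C@H]2CO[Si](c6ccccc6)(c7ccccc7)C(C)(C)C)ccc1O[Si](C(C)C)(C(C)C)C(C)C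
F9 | step 12 | methyl 3-methoxy-4-[3-methoxy-4-(triisopropylsilyloxy)benzyloxy]-5-vinylbenzoate | COc1cc(COc2c(OC)cc(C(=O)OC)cc2C=C)ccc1O[Si](C(C)C)(C(C)C)C(C)C
F10 | step 12 | methyl 3-(2-hydroxyethyl)-5-methoxy-4-[3-methoxy-4-(triisopropylsilyloxy)benzyloxy]benzoate | COc1cc(COc2c(OC)cc(C(=O)OC)cc2CCO)ccc1O[Si](C(C)C)(C(C)C)C(C)C
F11 | step 12 | 2-{3-methoxy-5-(methoxycarbonyl)-2-[3-methoxy-4-(triisopropylsilyloxy)benzyloxy]phenyl}acetic acid | COc1cc(COc2c(OC)cc(C(=O)OC)cc2CC(=O)O)ccc1O[Si](C(C)C)(C(C)C)C(C)C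
F12 | step 12 | methyl 3-methoxy-5-(2-methoxy-2-oxoethyl)-4-[3-methoxy-4-(triisopropylsilyloxy)benzyloxy]benzoate | COc1cc(COc2c(OC)cc(C(=O)OC)cc2CC(=O)OC)ccc1O[Si](C(C)C)(C(C)C)C(C)C
F13 | step 12 | methyl 3-(1-diazo-2-methoxy-2-oxoethyl)-5-methoxy-4-[3-methoxy-4-(triisopropylsilyloxy)benzyloxy]benzoate | COc1cc(COc2c(OC)cc(C(=O)OC)cc2C(=[N+]=[N-])C(=O)OC)ccc1O[Si](C(C)C)(C(C)C)C(C)C
F14 | step 12 | dimethyl (2R,3S)-7-methoxy-2-[3-methoxy-4-(triisopropylsilyloxy)phenyl]-2,3-dihydrobenzofuran-3,5-dicarboxylate (cis) | COc1cc([C@@H]2Oc3c(OC)cc(C(=O)OC)cc3[C@@H]2C(=O)OC)ccc1O[Si](C(C)C)(C(C)C)C(C)C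
F15 | step 12 | dimethyl (2R,3R)-7-methoxy-2-[3-methoxy-4-(triisopropylsilyloxy)phenyl]-2,3-dihydrobenzofuran-3,5-dicarboxylate (trans) | COc1cc([C@@H]2Oc3c(OC)cc(C(=O)OC)cc3[C@H]2C(=O)OC)ccc1O[Si](C(C)C)(C(C)C)C(C)C
F16 | step 12 | methyl (2R,3S)-3-(hydroxymethyl)-7-methoxy-2-[3-methoxy-4-(triisopropylsilyloxy)phenyl]-2,3-dihydrobenzofuran-5-carboxylate | COc1cc([C@@H]2Oc3c(OC)cc(C(=O)OC)cc3[C@H]2CO)ccc1O[Si](C(C)C)(C(C)C)C(C)C
F17 | step 11 | methyl 3-[2-(tert-butyldiphenylsilyloxy)-1-(p-tolylthio)ethyl]-4-hydroxy-5-methoxybenzoate (racemic) | COc1cc(C(=O)OC)cc(C(CO[Si](c2ccccc2)(c2ccccc2)C(C)(C)C)Sc2ccc(C)cc2)c1O
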